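**Retrosynthetic overview**
- The target comes from 4'-benzyloxy-5,6,7,8-tetramethoxyflavone by O-debenzylation in the last step.
- Ring C is the only ring formed: O1–C8a, C4–C4a and O1–C2 are cut in one operation back to 3,4,5,6-tetramethoxybenzyne and 3-[4-(benzyloxy)phenyl]propiolic acid; rings A and B are bought.
- The strategy rests on ring A carrying methoxy groups on all of C5, C6, C7 and C8: the aryne across C4a–C8a is symmetric, either terminus can become C8a or C4a, and no regiochemical question arises.
- The aryne precursor (ortho-silylaryl triflate) comes from 1,2,3,4-tetramethoxybenzene by ortho-metalation/hydroxylation, bromination, O-silylation and retro-Brook shift/triflation.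
- The acid comes from 1-(benzyloxy)-4-iodobenzene and propiolic acid by copper-free Sonogashira coupling.

Key step: step 6

Remark: the target is planar and has no stereocentre or other stereogenic element, so the route needs no stereocontrol.

**Route**

Step 1
Reactants: 1 1,2,3,4-tetramethoxybenzene
Product: 4 2,3,4,5-tetramethoxyphenol, via (2,3,4,5-tetramethoxyphenyl)lithium 2 (not isolated), via lithium aryltrimethoxyborate 3 (not isolated)
Conditions: n-BuLi, TMEDA, THF–hexane, 0 °C → rt; B(OMe)3, −78 °C → rt; 30% H2O2, AcOH, 0 °C → rt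
Reagents that add atoms: hydrogen peroxide, OO
Why: Directed ortho-metalation next to a methoxy group (the two ring hydrogens are equivalent), borylation and boronate oxidation should put the hydroxyl on the ring carbon that later becomes C8a/C4a.

Step 2
Reactants: 4 2,3,4,5-tetramethoxyphenol
Product: 5 2-bromo-3,4,5,6-tetramethoxyphenol
Conditions: NBS (1.0 equiv), CH2Cl2, −40 → 0 °C, dark
Reagents that add atoms: N-bromosuccinimide, O=C1CCC(=O)N1Br
Why: Electrophilic aromatic bromination can only occur at the single free ring carbon, which is ortho to the hydroxyl and activated by ortho and para methoxy groups; low temperature and anhydrous medium are chosen to suppress oxidation of the phenol.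

Step 3
Reactants: 5 2-bromo-3,4,5,6-tetramethoxyphenol
Product: 6 (2-bromo-3,4,5,6-tetramethoxyphenoxy)trimethylsilane
Conditions: HMDS, THF, reflux; volatiles removed in vacuo, crude used directly
Reagents that add atoms: hexamethyldisilazane, C[Si](C)(C)N[Si](C)(C)C
Why: O-silylation of a phenol with HMDS is clean and gives only ammonia as by-product, so the moisture-sensitive silyl ether can be carried on without purification.

Step 4
Reactants: 6 (2-bromo-3,4,5,6-tetramethoxyphenoxy)trimethylsilane
Product: 9 2,3,4,5-tetramethoxy-6-(trimethylsilyl)phenyl trifluoromethanesulfonate, via ortho-silyloxy aryllithium 7 (not isolated), via lithium ortho-silylphenoxide 8 (not isolated)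
Conditions: n-BuLi (1.1 equiv), THF, −100 → −78 °C; Tf2O (1.2 equiv), −100 °C → rt
Reagents that add atoms: trifluoromethanesulfonic anhydride, O=S(=O)(OS(=O)(=O)C(F)(F)F)C(F)(F)F
Why: Bromine–lithium exchange followed by 1,3-O→C silyl migration (retro-Brook rearrangement) is driven by formation of the lithium phenoxide, which is then trapped as the triflate; this is the standard one-flask entry to ortho-silylaryl triflates.

Step 5
Reactants: 10 1-(benzyloxy)-4-iodobenzene; 11 propiolic acid
Product: 12 3-[4-(benzyloxy)phenyl]prop-2-ynoic acid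
Conditions: Pd(PPh3)4 (2.5 mol%), DBU (2.4 equiv), DMSO, 30–35 °C; then cold aq. HCl to pH 2–3
Reagents that add atoms: none
Why: Copper-free Sonogashira-type coupling of the aryl iodide with the DBU propiolate should proceed near room temperature, where the alkynoate does not lose CO2, and the benzyl ether is inert.

Step 6
Reactants: 9 2,3,4,5-tetramethoxy-6-(trimethylsilyl)phenyl trifluoromethanesulfonate; 12 3-[4-(benzyloxy)phenyl]prop-2-ynoic acid
Product: 16 4'-benzyloxy-5,6,7,8-tetramethoxyflavone, via 3,4,5,6-tetramethoxybenzyne 13 (not isolated), via ortho-caesioaryl ester 14 (not isolated), via caesium ortho-acylphenoxide 15 (not isolated)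
Conditions: 9 (1.5 equiv), 12 (1.0 equiv), CsF (4 equiv), THF, 125 °C, sealed tube
Reagents that add atoms: none
Why: Fluoride removes the silyl group of 9 and triflate leaves to give symmetric aryne 13; the caesium carboxylate of 12 adds through oxygen to either equivalent terminus (O1–C8a), and the ortho-aryl anion 14 attacks its own ester carbonyl through a four-membered transition state that opens to the ortho-acylphenoxide 15, forming C4–C4a by a 1,3-O→C acyl shift (anionic Fries type). This is the known insertion of arynes into the C–O bond of carboxylic acids to give o-hydroxyaryl ketones, which with arylpropiolic acids is known to run on to flavones. Ring C closes by 6-endo-dig oxa-Michael addition of the phenoxide oxygen to the β-carbon of the ynone (O1–C2), and the resulting allenolate is protonated at C3 by the proton the acid delivered to the medium. No stereocentre is formed. The step needs acyl transfer to outrun protonation of 14, which the aprotic medium and 125 °C favour, and 6-endo to outrun 5-exo closure (flavone against aurone), which a free phenoxide in an aprotic solvent adding to an aryl-terminated ynone favours.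

Step 7
Reactants: 16 4'-benzyloxy-5,6,7,8-tetramethoxyflavone
Product: 17 4'-hydroxy-5,6,7,8-tetramethoxyflavone
Conditions: H2 (1 atm), 10% Pd/C, EtOAc–MeOH, rt, stopped when 16 is consumed
Reagents that add atoms: none
Why: Hydrogenolysis of the benzyl aryl ether should be much faster than reduction of the vinylogous-ester C2=C3 bond, and it leaves all four methyl ethers intact, unlike Lewis-acid dealkylation, which would attack the peri 5-methoxy group.

**Compound list**
1 | 1,2,3,4-tetramethoxybenzene | COc1ccc(OC)c(OC)c1OC | starting material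
2 | (2,3,4,5-tetramethoxyphenyl)lithium | [Li]c1cc(OC)c(OC)c(OC)c1OC | intermediate
3 | lithium trimethoxy(2,3,4,5-tetramethoxyphenyl)borate | [Li+].CO[B-](OC)(OC)c1cc(OC)c(OC)c(OC)c1OC | intermediate
4 | 2,3,4,5-tetramethoxyphenol | Oc1cc(OC)c(OC)c(OC)c1OC | intermediate
5 | 2-bromo-3,4,5,6-tetramethoxyphenol | Oc1c(Br)c(OC)c(OC)c(OC)c1OC | intermediate
6 | (2-bromo-3,4,5,6-tetramethoxyphenoxy)trimethylsilane | C[Si](C)(C)Oc1c(Br)c(OC)c(OC)c(OC)c1OC | intermediate
7 | [2,3,4,5-tetramethoxy-6-(trimethylsilyloxy)phenyl]lithium | C[Si](C)(C)Oc1c([Li])c(OC)c(OC)c(OC)c1OC | intermediate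
8 | lithium 2,3,4,5-tetramethoxy-6-(trimethylsilyl)phenoxide | [Li+].[O-]c1c([Si](C)(C)C)c(OC)c(OC)c(OC)c1OC | intermediate
9 | 2,3,4,5-tetramethoxy-6-(trimethylsilyl)phenyl trifluoromethanesulfonate | COc1c(OC)c(OC)c([Si](C)(C)C)c(OS(=O)(=O)C(F)(F)F)c1OC | intermediate
10 | 1-(benzyloxy)-4-iodobenzene | Ic1ccc(OCc2ccccc2)cc1 | starting material
11 | propiolic acid | OC(=O)C#C | starting material
12 | 3-[4-(benzyloxy)phenyl]prop-2-ynoic acid | OC(=O)C#Cc1ccc(OCc2ccccc2)cc1 | intermediate
13 | 3,4,5,6-tetramethoxybenzyne | COC1=C(OC)C(OC)=C(OC)C#C1 | intermediate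
14 | [2-({3-[4-(benzyloxy)phenyl]prop-2-ynoyl}oxy)-3,4,5,6-tetramethoxyphenyl]caesium | COc1c(OC)c(OC)c([Cs])c(OC(=O)C#Cc2ccc(OCc3ccccc3)cc2)c1OC | intermediate
15 | caesium 2-{3-[4-(benzyloxy)phenyl]prop-2-ynoyl}-3,4,5,6-tetramethoxyphenoxide | [Cs+].[O-]c1c(OC)c(OC)c(OC)c(OC)c1C(=O)C#Cc1ccc(OCc2ccccc2)cc1 | intermediate
16 | 4'-benzyloxy-5,6,7,8-tetramethoxyflavone (2-[4-(benzyloxy)phenyl]-5,6,7,8-tetramethoxy-4H-chromen-4-one) | COc1c(OC)c(OC)c2c(=O)cc(-c3ccc(OCc4ccccc4)cc3)oc2c1OC | intermediate
17 | 4'-hydroxy-5,6,7,8-tetramethoxyflavone | COc1c(OC)c(OC)c2c(=O)cc(-c3ccc(O)cc3)oc2c1OC | target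

**Step count**
Total steps: 7. Longest linear sequence: 6 steps (steps 1, 2, 3, 4, 6, 7); step 5 is the one-step side branch.

**Steps most likely to fail**

Step 6. The aryl anion may be protonated before the acyl shift (stopping at O-arylation), the propiolate may lose CO2 at 125 °C, or the closure may turn 5-exo. The fallback builds ring C by the classical chalcone route, setting out from phenol 4. C-acetylation at its only free ring carbon with acetic acid and BF3·OEt2 at 80 °C would give 1-(2-hydroxy-3,4,5,6-tetramethoxyphenyl)ethan-1-one F1. Claisen–Schmidt condensation of this ketone with commercial 4-(benzyloxy)benzaldehyde (KOH, EtOH, rt) would give (E)-3-[4-(benzyloxy)phenyl]-1-(2-hydroxy-3,4,5,6-tetramethoxyphenyl)prop-2-en-1-one F2. Oxidative cyclisation with catalytic iodine in DMSO at 120 °C would return to the route at flavone 16.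

Step 4. The aryllithium may be quenched by adventitious protons, or the O→C silyl shift may be incomplete in the fully substituted ring. The fallback replaces the intramolecular shift by an external silyl quench on a protected phenol, setting out from bromophenol 5. Benzylation (BnBr, K2CO3, DMF) would give 1-(benzyloxy)-2-bromo-3,4,5,6-tetramethoxybenzene F3. Bromine–lithium exchange with n-BuLi at −78 °C and quench with chlorotrimethylsilane would give [2-(benzyloxy)-3,4,5,6-tetramethoxyphenyl]trimethylsilane F4. Hydrogenolysis (H2, Pd/C, EtOAc) would free 2,3,4,5-tetramethoxy-6-(trimethylsilyl)phenol F5. Triflation with Tf2O and pyridine in CH2Cl2 at 0 °C would return to the route at triflate 9.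

Step 2. Oxidation of the very electron-rich phenol by the brominating agent may compete with ring substitution. The fallback reverses the order, bromine first and oxygen second, setting out from 1,2,3,4-tetramethoxybenzene 1. Monobromination with NBS in MeCN would give 1-bromo-2,3,4,5-tetramethoxybenzene F6. Deprotonation of its last ring hydrogen, which lies between bromine and a methoxy group, with LiTMP at −78 °C in the presence of triisopropyl borate would give lithium (2-bromo-3,4,5,6-tetramethoxyphenyl)triisopropoxyborate F7. Oxidation of this borate in the same flask with H2O2 and AcOH would return to the route at bromophenol 5.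

**Further compounds**
F1 | step 6 | 1-(2-hydroxy-3,4,5,6-tetramethoxyphenyl)ethan-1-one | CC(=O)c1c(O)c(OC)c(OC)c(OC)c1OC
F2 | step 6 | (E)-3-[4-(benzyloxy)phenyl]-1-(2-hydroxy-3,4,5,6-tetramethoxyphenyl)prop-2-en-1-one | O=C(/C=C/c1ccc(OCc2ccccc2)cc1)c1c(O)c(OC)c(OC)c(OC)c1OC
F3 | step 4 | 1-(benzyloxy)-2-bromo-3,4,5,6-tetramethoxybenzene | COc1c(OC)c(OC)c(Br)c(OCc2ccccc2)c1OC
F4 | step 4 | [2-(benzyloxy)-3,4,5,6-tetramethoxyphenyl]trimethylsilane | COc1c(OC)c(OC)c([Si](C)(C)C)c(OCc2ccccc2)c1OC
F5 | step 4 | 2,3,4,5-tetramethoxy-6-(trimethylsilyl)phenol | COc1c(OC)c(OC)c([Si](C)(C)C)c(O)c1OC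
F6 | step 2 | 1-bromo-2,3,4,5-tetramethoxybenzene | COc1cc(Br)c(OC)c(OC)c1OC
F7 | step 2 | lithium (2-bromo-3,4,5,6-tetramethoxyphenyl)triisopropoxyborate | [Li+].COc1c(Br)c([B-](OC(C)C)(OC(C)C)OC(C)C)c(OC)c(OC)c1OC
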